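**Plan**

- Retrosynthesis: the peroxide is cut at O1–C6 and O2–C3 (both oxygens come from O2), which re-joins C3–C6 and contracts the 1,2-dioxan-3-ol to cyclobutanol 16. Further cuts are C3–CH3 (MeLi), C4–CH3 (alkylation), the C3/C4/C5 unit (cyclopropylidene transfer to methyl ketone 6) and the side chain at C5'=C6' (cross-metathesis).
- Forward: the chain is joined first ((R)-citronellic acid → methyl ketone → cross-metathesis → hydrogenation). Then the four-membered carbocycle is made (3→4 spiroannelation), C4-Me and C3-Me are added, and the six-membered peroxide ring arises last by a 4→6 oxidative ring expansion.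
- Stereochemistry: C2' is bought with (R)-citronellic acid, C4 is set by SAMP-hydrazone methylation, and C3 settles under anomeric control. C6 is created by O2 capture on a planar radical with no reliable facial control, so its 6R epimer (a ring diastereomer, because C4 is fixed) must be removed by chromatography. C1 and C2 of the cyclobutane need no control, as both become planar.
- Enabling feature: C3 (oxygen-bearing) and the fully substituted C6 are 1,4-related through C4–C5. Tying them into a cyclobutanol puts ring strain and a tertiary-radical site exactly across the bond into which O2 is inserted.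

Key step: step 9

Remark: ring atoms are numbered O1, O2, C3 (hemiketal), C4, C5, C6 and the side-chain centre is C2'; the hemiketal centre C3 is taken to equilibrate freely through the open hydroperoxy ketone.

**Route**

Step 1
Reactants: 1 (R)-citronellic acid [(3R)-3,7-dimethyloct-6-enoic acid]
Product: 3 (4R)-4,8-dimethylnon-7-en-2-one, via dilithium gem-diolate 2 (not isolated)
Conditions: MeLi (2.2 equiv), Et2O, 0 °C to rt; inverse quench into cold 1 M HCl
Reagents that add atoms: methyllithium, C[Li]
Why: Addition of an organolithium to a lithium carboxylate (methyl ketone synthesis from an acid) stops at the gem-diolate, which collapses only on quench, so no tertiary alcohol should form; the stereocentre is β to the carbonyl and is not touched.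

Step 2
Reactants: 3 (4R)-4,8-dimethylnon-7-en-2-one; 4 6-phenylhex-1-ene
Product: 5 (4R)-4-methyl-12-phenyldodec-7-en-2-one (E/Z mixture)
Conditions: Hoveyda–Grubbs II (5 mol %), 4 (3 equiv), CH2Cl2, 40 °C
Reagents that add atoms: none
Why: Olefin cross-metathesis exchanges the 2-methylprop-1-enyl terminus of 3 for the terminal alkene of 4 with loss of volatile isobutene; ketone and arene are inert and the E/Z ratio is irrelevant because the alkene is hydrogenated next.

Step 3
Reactants: 5 (4R)-4-methyl-12-phenyldodec-7-en-2-one
Product: 6 (4R)-4-methyl-12-phenyldodecan-2-one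
Conditions: H2 (1 atm), 5% Pt/C, EtOAc, 23 °C
Reagents that add atoms: none
Why: Heterogeneous catalytic hydrogenation of the disubstituted alkene; Pt is preferred to Pd to suppress double-bond migration toward the C4 stereocentre, and ketone and arene should survive at 1 atm.

Step 4
Reactants: 6 (4R)-4-methyl-12-phenyldodecan-2-one; 7 cyclopropyldiphenylsulfonium tetrafluoroborate
Product: 10 2-methyl-2-[(2R)-2-methyl-10-phenyldecyl]cyclobutan-1-one (both C2 epimers), via sulfonium cyclopropylide 8 (not isolated), via oxaspiropentane 9 (not isolated)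
Conditions: 7 (1.3 equiv), powdered KOH, DMSO, 25 °C; then LiBF4 (cat.), benzene, 25 °C
Reagents that add atoms: none
Why: Trost cyclobutanone spiroannelation: the reversibly formed cyclopropylide adds to the ketone and closes to the oxaspiropentane, whose Lewis-acid-induced cyclopropylcarbinyl-to-cyclobutyl 1,2-shift gives the 2,2-disubstituted cyclobutanone; the new quaternary centre forms as both epimers, which is harmless because it becomes planar in step 9.

Step 5
Reactants: 10 2-methyl-2-[(2R)-2-methyl-10-phenyldecyl]cyclobutan-1-one; 11 SAMP [(S)-1-amino-2-(methoxymethyl)pyrrolidine]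
Product: 12 (S)-2-(methoxymethyl)-N-{2-methyl-2-[(2R)-2-methyl-10-phenyldecyl]cyclobutylidene}pyrrolidin-1-amine (E hydrazone, both C2 epimers)
Conditions: 11 (1.5 equiv), TsOH·H2O (cat.), cyclohexane, reflux, Dean–Stark
Reagents that add atoms: none
Why: Condensation of the ketone with the chiral hydrazine (SAMP hydrazone formation); the amino group should settle anti to the quaternary C2, that is syn to the only enolisable position C4.

Step 6
Reactants: 12 SAMP hydrazone of 10
Product: 14 (S)-N-{(4R)-2,4-dimethyl-2-[(2R)-2-methyl-10-phenyldecyl]cyclobutylidene}-2-(methoxymethyl)pyrrolidin-1-amine, via lithium azaenolate 13 (not isolated)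
Conditions: LDA (1.2 equiv), THF, 0 °C; then MeI (1.5 equiv), −100 to −78 °C
Reagents that add atoms: iodomethane, CI
Why: Enders SAMP-hydrazone alkylation: deprotonation is possible only at C4, and the lithium-chelated methoxymethylpyrrolidine shields one face of the azaenolate, so that, by analogy with the SAMP methylation of cycloalkanones to (R)-2-methyl ketones, iodomethane should enter from the face that gives 4R whatever the C2 configuration.

Step 7
Reactants: 14 methylated SAMP hydrazone
Product: 15 (4R)-2,4-dimethyl-2-[(2R)-2-methyl-10-phenyldecyl]cyclobutan-1-one (both C2 epimers)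
Conditions: sat. aq. oxalic acid, Et2O, 23 °C
Reagents that add atoms: water, O
Why: Two-phase acid hydrolysis of the hydrazone regenerates the ketone under conditions that should not enolise the α-stereocentre C4 and takes the auxiliary into the aqueous phase as its oxalate.

Step 8
Reactants: 15 (4R)-2,4-dimethyl-2-[(2R)-2-methyl-10-phenyldecyl]cyclobutan-1-one
Product: 16 (4R)-1,2,4-trimethyl-2-[(2R)-2-methyl-10-phenyldecyl]cyclobutan-1-ol (mixture at C1 and C2)
Conditions: MeLi (1.5 equiv), Et2O, −78 °C; then H2O
Reagents that add atoms: methyllithium, C[Li]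
Why: 1,2-Addition of methyllithium to the strained, electrophilic cyclobutanone carbonyl should outrun enolisation at −78 °C; the carbinol configuration is irrelevant (C1 passes through a ketone in step 9) and C4 is untouched.

Step 9
Reactants: 16 (4R)-1,2,4-trimethyl-2-[(2R)-2-methyl-10-phenyldecyl]cyclobutan-1-ol
Product: 18 (3S,4R,6S)-3,4,6-trimethyl-6-[(2R)-2-methyl-10-phenyldecyl]-1,2-dioxan-3-ol, via hydroperoxy ketone 17 (not isolated)
Conditions: Co(acac)2 (20 mol %), O2 (1 atm), MeCN, 25 °C; SiO2 chromatography to remove the C6 epimer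
Reagents that add atoms: dioxygen, O=O
Why: Cobalt and O2 turn the tertiary cyclobutanol into a cobalt(III) alkoxide that fragments as an alkoxy radical, strain-driven β-scission of the C1–C2 bond gives the tertiary carbon radical (future C6) and the methyl ketone (future C3), O2 is captured at C6, and the resulting hydroperoxide 17 adds to the ketone. The closest known reaction type is the Co(acac)2/O2 oxidative ring expansion of cyclobutanols to 1,2-dioxan-3-ols, the four-ring counterpart of the Mn-catalysed cyclopropanol to 1,2-dioxolan-3-ol reaction. The 1,2-dioxane closes by reversible 6-exo-trig addition of the hydroperoxide oxygen to the carbonyl carbon (peroxy-hemiketalisation). C3 is set thermodynamically (anomeric OH axial, C3-Me equatorial, hence OH cis to the equatorial C4-Me), C4 is not a reacting centre and keeps the R configuration of 16 under these neutral conditions, and C6 is created by O2 capture on a planar acyclic radical for which the substrate offers no reliable facial bias, so both C6 epimers are expected and the 6R isomer is removed by chromatography as a ring cis/trans diastereomer. The step needs regioselective β-scission toward the quaternary carbon, which the tertiary-over-secondary radical stability should secure. All C1/C2 epimers of 16 converge because both centres become planar.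

**Compound list**

1 | (R)-citronellic acid, (3R)-3,7-dimethyloct-6-enoic acid | C[C@H](CCC=C(C)C)CC(=O)O | starting material
2 | dilithium (4R)-4,8-dimethylnon-7-ene-2,2-diolate | [Li+].[Li+].CC([O-])([O-])C[C@H](C)CCC=C(C)C | intermediate (not isolated)
3 | (4R)-4,8-dimethylnon-7-en-2-one | CC(=O)C[C@H](C)CCC=C(C)C | intermediate
4 | 6-phenylhex-1-ene | C=CCCCCc1ccccc1 | starting material
5 | (4R)-4-methyl-12-phenyldodec-7-en-2-one (E/Z) | CC(=O)C[C@H](C)CCC=CCCCCc1ccccc1 | intermediate
6 | (4R)-4-methyl-12-phenyldodecan-2-one | CC(=O)C[C@H](C)CCCCCCCCc1ccccc1 | intermediate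
7 | cyclopropyldiphenylsulfonium tetrafluoroborate | F[B-](F)(F)F.C1CC1[S+](c1ccccc1)c1ccccc1 | starting material
8 | diphenylsulfonium cyclopropylide | C1C[C-]1[S+](c1ccccc1)c1ccccc1 | intermediate (not isolated)
9 | 2-methyl-2-[(2R)-2-methyl-10-phenyldecyl]-1-oxaspiro[2.2]pentane (both C2 epimers) | CC1(C[C@H](C)CCCCCCCCc2ccccc2)OC12CC2 | intermediate (not isolated)
10 | 2-methyl-2-[(2R)-2-methyl-10-phenyldecyl]cyclobutan-1-one (both C2 epimers) | CC1(C[C@H](C)CCCCCCCCc2ccccc2)CCC1=O | intermediate
11 | SAMP, (S)-1-amino-2-(methoxymethyl)pyrrolidine | COC[C@@H]1CCCN1N | starting material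
12 | (S)-2-(methoxymethyl)-N-{2-methyl-2-[(2R)-2-methyl-10-phenyldecyl]cyclobutylidene}pyrrolidin-1-amine (E, both C2 epimers) | COC[C@@H]1CCCN1/N=C2\CCC2(C)C[C@H](C)CCCCCCCCc1ccccc1 | intermediate
13 | lithium azaenolate of 12 | [Li+].COC[C@@H]1CCCN1[N-]C1=CCC1(C)C[C@H](C)CCCCCCCCc1ccccc1 | intermediate (not isolated)
14 | (S)-N-{(4R)-2,4-dimethyl-2-[(2R)-2-methyl-10-phenyldecyl]cyclobutylidene}-2-(methoxymethyl)pyrrolidin-1-amine (both C2 epimers) | COC[C@@H]1CCCN1/N=C2\[C@H](C)CC2(C)C[C@H](C)CCCCCCCCc1ccccc1 | intermediate
15 | (4R)-2,4-dimethyl-2-[(2R)-2-methyl-10-phenyldecyl]cyclobutan-1-one (both C2 epimers) | C[C@@H]1CC(C)(C[C@H](C)CCCCCCCCc2ccccc2)C1=O | intermediate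
16 | (4R)-1,2,4-trimethyl-2-[(2R)-2-methyl-10-phenyldecyl]cyclobutan-1-ol (mixture at C1 and C2) | C[C@@H]1CC(C)(C[C@H](C)CCCCCCCCc2ccccc2)C1(C)O | intermediate
17 | (3R,5S,7R)-5-hydroperoxy-3,5,7-trimethyl-15-phenylpentadecan-2-one | C[C@H](CCCCCCCCc1ccccc1)C[C@@](OO)(C)C[C@@H](C)C(C)=O | intermediate (not isolated)
18 | (3S,4R,6S)-3,4,6-trimethyl-6-[(2R)-2-methyl-10-phenyldecyl]-1,2-dioxan-3-ol | C[C@H](CCCCCCCCc1ccccc1)C[C@@]1(C)C[C@@H](C)[C@@](C)(O)OO1 | target

**Step count and risks**

Total step count: 9. Longest linear sequence: 9 steps (from 1).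

Steps most likely to fail:

Step 9. The alkoxy radical may cleave toward C4 instead of C2, cobalt may reduce the hydroperoxide to the alcohol, or the peroxy hemiketal may undergo C–C cleavage. The face-unselective O2 capture at C6 is inherent and is not cured by the fallback. The fallback replaces the ring expansion by an acyclic hydroperoxidation; it sets out from 6 and returns at 17.
- Kinetic enolisation of 6 (KHMDS, THF, −78 °C) and trapping with PhNTf2 should give the vinyl triflate (4R)-4-methyl-12-phenyldodec-1-en-2-yl trifluoromethanesulfonate F1.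
- Negishi coupling (Pd(PPh3)4, THF/DMA) with [(2S)-3-methoxy-2-methyl-3-oxopropyl]zinc bromide F2, made from commercial methyl (S)-3-bromo-2-methylpropanoate and zinc dust, should give methyl (2R,6R)-2,6-dimethyl-4-methylidene-14-phenyltetradecanoate F3. The future C4 then comes from the chiral pool.
- MeNHOMe·HCl/iPrMgCl should give the Weinreb amide (2R,6R)-N-methoxy-N,2,6-trimethyl-4-methylidene-14-phenyltetradecanamide F4, and MeMgBr the ketone (3R,7R)-3,7-dimethyl-5-methylidene-15-phenylpentadecan-2-one F5.
- Mukaiyama–Isayama hydroperoxysilylation (Co(thd)2 cat., O2, Et3SiH, DCE) should place the silyl peroxide at the tertiary carbon to give (3R,7R)-3,5,7-trimethyl-15-phenyl-5-[(triethylsilyl)peroxy]pentadecan-2-one F6.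
- TBAF/AcOH should free hydroperoxide 17, which closes to 18; C6 again arises as both epimers, separated as in the main route.

Step 6. Azaenolate formation on the hindered, strained hydrazone may be incomplete, or the C2 substituents may erode the facial control. The fallback replaces the auxiliary by catalytic asymmetric hydrogenation; it sets out from 10 and returns at 15.
- α-Methylenation of 10 (paraformaldehyde, iPr2NH·TFA, THF, reflux) should give 2-methyl-4-methylidene-2-[(2R)-2-methyl-10-phenyldecyl]cyclobutan-1-one F7.
- Hydrogenation of the exocyclic enone with a Ru(OAc)2(BINAP) catalyst (H2, MeOH), with the BINAP enantiomer chosen in a trial to give 4R, should deliver 15.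

Step 4. The methyl ketone may enolise and undergo aldol condensation under KOH/DMSO, or the oxaspiropentane may rearrange incompletely. The fallback replaces the ylide by an organolithium addition and pinacol-type ring expansion; it sets out from 6 and returns at 10.
- Cyclopropyl phenyl sulfide and n-BuLi (THF, 0 °C) give 1-lithio-1-(phenylsulfanyl)cyclopropane F8.
- Addition of F8 to 6 at −78 °C should give the carbinol (4R)-4-methyl-12-phenyl-2-[1-(phenylsulfanyl)cyclopropyl]dodecan-2-ol F9.
- TsOH in wet benzene at reflux should ionise the carbinol, expand the cyclopropane to the sulfur-stabilised cyclobutyl cation and hydrolyse it to 10.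

**Further compounds**

F1 | step 9 | (4R)-4-methyl-12-phenyldodec-1-en-2-yl trifluoromethanesulfonate | C=C(OS(=O)(=O)C(F)(F)F)C[C@H](C)CCCCCCCCc1ccccc1
F2 | step 9 | [(2S)-3-methoxy-2-methyl-3-oxopropyl]zinc bromide | COC(=O)[C@H](C)C[Zn]Br
F3 | step 9 | methyl (2R,6R)-2,6-dimethyl-4-methylidene-14-phenyltetradecanoate | COC(=O)[C@H](C)CC(=C)C[C@H](C)CCCCCCCCc1ccccc1
F4 | step 9 | (2R,6R)-N-methoxy-N,2,6-trimethyl-4-methylidene-14-phenyltetradecanamide | CON(C)C(=O)[C@H](C)CC(=C)C[C@H](C)CCCCCCCCc1ccccc1
F5 | step 9 | (3R,7R)-3,7-dimethyl-5-methylidene-15-phenylpentadecan-2-one | CC(=O)[C@H](C)CC(=C)C[C@H](C)CCCCCCCCc1ccccc1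
F6 | step 9 | (3R,7R)-3,5,7-trimethyl-15-phenyl-5-[(triethylsilyl)peroxy]pentadecan-2-one (both C5 epimers) | CC(=O)[C@H](C)CC(C)(OO[Si](CC)(CC)CC)C[C@H](C)CCCCCCCCc1ccccc1
F7 | step 6 | 2-methyl-4-methylidene-2-[(2R)-2-methyl-10-phenyldecyl]cyclobutan-1-one | C=C1CC(C)(C[C@H](C)CCCCCCCCc2ccccc2)C1=O
F8 | step 4 | 1-lithio-1-(phenylsulfanyl)cyclopropane | [Li]C1(Sc2ccccc2)CC1
F9 | step 4 | (4R)-4-methyl-12-phenyl-2-[1-(phenylsulfanyl)cyclopropyl]dodecan-2-ol | CC(O)(C[C@H](C)CCCCCCCCc1ccccc1)C1(Sc2ccccc2)CC1
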